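The earlier runs and the new flask come from a simulation for an exercise, noise included.

The vessel holds X and Q from the start, and D goes in by portions; Z is what is counted.

all flasks: X 0.010 M
- violet: Q 0.013 M; D 0.011 M (in portions, 3); the very flask that is asked about, followed so far; portions every 1.0 h
- flask: Q 0.0130 M; D 0.0110 M (in portions, 3); the portions of D follow each other after 1.0 h, the first at the start; time 15 d

violet run (percent of the X charged)

| time / d | X / % | Z / % |
|---|---|---|
| 0.250 | 76.7 | 3.3 |
| 0.500 | 71.4 | 8.8 |
| 1.25 | 71.5 | 18.4 |
| 3.00 | 68.7 | 25.6 |

(each reading ± 1 percentage point)

- the numbers in the tables scatter with a standard deviation of 1 percentage point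

- how much of the X has reacted by 15 d
- how much Z there is at 15 d, in percent of the X charged
- amount of Z if the flask were left three thousand times as long, in percent of the X charged

X stands at 71.4 % at 0.500 d and 68.7 % at 3.00 d, nearly flat, although the D charged is 1.10 times the X. A balance of D on the last reading of the violet run, taking one D per X lost, gives the capture share 0.285: the fraction of the D charged that ends on X. On this balance, itself a reading with its scatter, the other 0.715 of D does not end on X.

A neighbouring flask looks nearly the same: X and Q as before, but D at 2.70 times the X. If the capture share holds, X lost is that share times D per X, so this reckoning gives 31.3 % for the flask and 76.8 % for the neighbour. This reckoning leaves X over in both, and the two flasks differ in the charge of D.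

The forecast gives 34 % reacted (29 % to 45 %), 32 % of Z (27 % to 42 %) and 36 % of Z on long standing, with a range up to 95 %, since “a real slow route could carry it much higher”. Its conversion lies above this reckoning.

The flask gives 29.5 % reacted and 28.5 % of Z at 15 d, and 28.5 % of Z left far longer, below the forecast.

    E + L → Z (k = 0.228 L mol⁻¹ min⁻¹)
    2 E → G (k = 0.0102 L mol⁻¹ min⁻¹)
    D + Q → L (k = 0.220 L mol⁻¹ min⁻¹)
    X + D → E (k = 0.168 L mol⁻¹ min⁻¹)
    D → J (k = 0.00157 min⁻¹)

At the start, with full charges, D is taken by X at 2.42 d⁻¹, by Q at 4.12 d⁻¹ and turns into J at 2.26 d⁻¹, so X takes less than the other two together. D, the limiting reagent, ends at 0 % of its charge, less than X at 70 % of its own; 0.268 of it reached X in the flask, and the neighbour reacts 67.0 % against the reckoned 76.8 %, a capture share of 0.248.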